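**Plan**

- Feature: numbering C1–C7 from ring A (guaiacyl) to ring B (4-hydroxyphenyl), the C5 carbonyl lies between C4H2 and C6H2 and is flanked by oxygen on C3 and C7. This is the pattern a single C5 acyl dianion equivalent leaves after opening two terminal epoxides.
- Retrosynthesis: remove the three silyl groups, re-mask C5 as a 1,3-dithiane and reduce C3 to a carbinol. Then cut C5–C6 and C4–C5 to reach 2-TBS-1,3-dithiane, an (R)-aryl oxirane (C6–C7 with ring B) and a racemic styryl oxirane (C1–C4 with ring A).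
- Forward: the chain is joined in one flask, C5–C6 first, then silyl transfer from C5 to O7, then C4–C5. No ring is formed. Oxidation at C3, unmasking of C5 and desilylation finish the route.
- Stereochemistry: C7 is set by a Corey–Bakshi–Shibata reduction of the phenacyl bromide and is never touched again (R in the oxirane, S in the chain through CIP ranking only). The (E)-C1=C2 alkene comes from coniferaldehyde. C3 is racemic and is erased by oxidation.

Key step: step 7

Remark: the C3 enol/C5 ketone of the target is one tautomer of a β-diketone whose enol geometry equilibrates through the diketo form, so only the (E)-C1=C2 alkene and the (7S) carbinol are treated as fixed stereo-elements.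

**Route**

Step 1
Reactants: 1 2-bromo-1-(4-hydroxyphenyl)ethanone
Product: 2 2-bromo-1-[4-(triisopropylsilyloxy)phenyl]ethanone
Conditions: TIPSOTf, 2,6-lutidine, CH2Cl2, −78 → 0 °C
Reagents that add atoms: triisopropylsilyl trifluoromethanesulfonate (TIPSOTf), CC(C)[Si](C(C)C)(C(C)C)OS(=O)(=O)C(F)(F)F
Why: O-silylation of the phenol by a silyl triflate with a hindered pyridine base is fast at low temperature and avoids nucleophilic amines that would quaternise on the α-bromoketone.

Step 2
Reactants: 2 2-bromo-1-[4-(triisopropylsilyloxy)phenyl]ethanone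
Product: 3 (R)-2-bromo-1-[4-(triisopropylsilyloxy)phenyl]ethanol
Conditions: (R)-tetrahydro-1-methyl-3,3-diphenyl-1H,3H-pyrrolo[1,2-c][1,3,2]oxazaborole (10 mol %), BH3·SMe2, THF, 0 °C, slow addition of 2; then MeOH
Reagents that add atoms: none
Why: Corey–Bakshi–Shibata reduction, in which the (R)-oxazaborolidine holds borane and the ketone with the aryl group in the large-group position, so hydride should reach the face that gives the (R)-bromohydrin (CH2Br outranks aryl), as is usual for phenacyl halides.

Step 3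
Reactants: 3 (R)-2-bromo-1-[4-(triisopropylsilyloxy)phenyl]ethanol
Product: 4 (R)-2-[4-(triisopropylsilyloxy)phenyl]oxirane
Conditions: NaH, THF, 0 °C
Reagents that add atoms: none
Why: intramolecular Williamson etherification (3-exo-tet closure of the alkoxide on CH2Br) forms the oxirane without touching the benzylic centre, so (R) is retained, and a non-nucleophilic hydride base spares the aryl silyl ether.

Step 4
Reactants: 5 coniferaldehyde, (E)-3-(4-hydroxy-3-methoxyphenyl)prop-2-enal
Product: 6 (E)-3-[3-methoxy-4-(triisopropylsilyloxy)phenyl]prop-2-enal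
Conditions: TIPSCl, imidazole, DMF, 0 °C → rt
Reagents that add atoms: chlorotriisopropylsilane (TIPSCl), CC(C)[Si](Cl)(C(C)C)C(C)C
Why: imidazole-mediated O-silylation of the acidic vinylogous phenol is routine, and TIPS is chosen because it should withstand the ylide and organolithium steps that follow.

Step 5
Reactants: 6 (E)-3-[3-methoxy-4-(triisopropylsilyloxy)phenyl]prop-2-enal
Product: 7 racemic 2-[(E)-2-(3-methoxy-4-triisopropylsilyloxyphenyl)ethenyl]oxirane
Conditions: Me3S+ I−, n-BuLi, THF, −10 °C; then 6, −10 °C → rt; filtration through basic Al2O3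
Reagents that add atoms: trimethylsulfonium iodide, C[S+](C)C.[I-]
Why: Corey–Chaykovsky epoxidation, in which dimethylsulfonium methylide adds 1,2 to the enal carbonyl and the alkoxide displaces Me2S, should give the styryl oxirane with the (E)-alkene intact; the new C3 centre is left racemic on purpose because it is oxidised in step 8.

Step 6
Reactants: 8 1,3-dithiane
Product: 10 2-(tert-butyldimethylsilyl)-1,3-dithiane, via 2-lithio-1,3-dithiane 9 (not isolated)
Conditions: n-BuLi, THF, −30 °C; then TBSCl, −78 °C → rt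
Reagents that add atoms: tert-butyldimethylsilyl chloride (TBSCl), CC(C)(C)[Si](C)(C)Cl
Why: C2 deprotonation of the dithiane (Corey–Seebach umpolung) followed by C-silylation of the anion is the standard way to the silyl linchpin.

Step 7
Reactants: 10 2-(tert-butyldimethylsilyl)-1,3-dithiane; 4 (R)-2-[4-(triisopropylsilyloxy)phenyl]oxirane; 7 racemic 2-[(E)-2-(3-methoxy-4-triisopropylsilyloxyphenyl)ethenyl]oxirane
Product: 14 (1E,7S)-7-(tert-butyldimethylsilyloxy)-1-[3-methoxy-4-(triisopropylsilyloxy)phenyl]-7-[4-(triisopropylsilyloxy)phenyl]-5,5-(propane-1,3-diyldisulfanediyl)hept-1-en-3-ol (C5 dithiane; both C3 epimers), via 2-lithio-2-(tert-butyldimethylsilyl)-1,3-dithiane 11 (not isolated), via C-silyl lithium alkoxide 12 (not isolated), via O-silyl 2-lithiodithiane 13 (not isolated)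
Conditions: t-BuLi, Et2O, −78 → −45 °C; 4, Et2O, −78 → −25 °C; then 7 in THF–HMPA, −78 → 0 °C; H2O
Reagents that add atoms: none
Why: Lithiated 10 (11) opens oxirane 4 by SN2 attack at its unsubstituted CH2 to forge C5–C6 and give lithium alkoxide 12, which in ether keeps silicon on carbon; HMPA then loosens the O–Li pair, a 1,4-Brook shift carries the TBS group from C5 to the C7 oxygen, and the dithiane-stabilised carbanion 13 so formed opens oxirane 7 at its CH2 to forge C4–C5. The closest known reaction type is the three-component linchpin coupling of a 2-silyl-1,3-dithiane with two different epoxides by solvent-gated anion relay. No ring is closed, so no mode of closure applies; two acyclic C–C bonds are made. No stereocentre is created: C7 keeps the configuration of 4 because its benzylic carbon is not attacked (R in the oxirane reads S in the chain only because the CIP ranking of the CH2 and aryl branches inverts), and C3 is inherited from racemic 7 as both epimers, which step 8 merges. The step needs terminal over benzylic opening of 4, which the bulky tertiary anion and the absence of any Lewis acid should secure, and SN2 over SN2' or internal opening of 7, which the free oxirane CH2 and the aryl group shielding the far alkene terminus should secure. Timing is the third requirement, met by adding HMPA only together with 7 so that 11 cannot consume two molecules of 4.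

Step 8
Reactants: 14 (1E,7S)-7-(tert-butyldimethylsilyloxy)-1-[3-methoxy-4-(triisopropylsilyloxy)phenyl]-7-[4-(triisopropylsilyloxy)phenyl]-5,5-(propane-1,3-diyldisulfanediyl)hept-1-en-3-ol
Product: 15 (1E,7S)-7-(tert-butyldimethylsilyloxy)-1-[3-methoxy-4-(triisopropylsilyloxy)phenyl]-7-[4-(triisopropylsilyloxy)phenyl]-5,5-(propane-1,3-diyldisulfanediyl)hept-1-en-3-one
Conditions: activated MnO2, CH2Cl2, rt
Reagents that add atoms: none
Why: allylic oxidation on activated MnO2 is selective for the styryl-conjugated carbinol, should leave the dithiane sulfur atoms and the silyl ethers alone, and merges the two C3 epimers into one enone.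

Step 9
Reactants: 15 (1E,7S)-7-(tert-butyldimethylsilyloxy)-1-[3-methoxy-4-(triisopropylsilyloxy)phenyl]-7-[4-(triisopropylsilyloxy)phenyl]-5,5-(propane-1,3-diyldisulfanediyl)hept-1-en-3-one
Product: 16 (1E,7S)-7-(tert-butyldimethylsilyloxy)-1-[3-methoxy-4-(triisopropylsilyloxy)phenyl]-7-[4-(triisopropylsilyloxy)phenyl]hept-1-ene-3,5-dione (drawn as its C3 enol)
Conditions: MeI, CaCO3, MeCN–H2O (9:1), 40 °C
Reagents that add atoms: water, O
Why: alkylative dithiane hydrolysis, in which S-methylation turns sulfur into a leaving group, water adds to the thionium ion and CaCO3 takes up the HI, should release the C5 ketone under near-neutral conditions that keep the three silyl ethers and the β-silyloxy ketone intact.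

Step 10
Reactants: 16 (1E,7S)-7-(tert-butyldimethylsilyloxy)-1-[3-methoxy-4-(triisopropylsilyloxy)phenyl]-7-[4-(triisopropylsilyloxy)phenyl]hept-1-ene-3,5-dione
Product: 17 (1E,7S)-7-hydroxy-1-(4-hydroxy-3-methoxyphenyl)-7-(4-hydroxyphenyl)hept-1-ene-3,5-dione as its C3 enol (CNP0206527.1)
Conditions: Bu4NF, AcOH (1:1), THF, 0 °C → rt
Reagents that add atoms: none
Why: fluoride-mediated desilylation buffered by acetic acid should cleave the two aryl TIPS ethers and the benzylic TBS ether without building up phenoxide or alkoxide, which suppresses E1cB dehydration to the dienone and retro-aldol cleavage, and C7 is not involved and stays (S).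

**Compound list**

1 | 2-bromo-1-(4-hydroxyphenyl)ethanone | O=C(CBr)c1ccc(O)cc1 | starting material
2 | 2-bromo-1-[4-(triisopropylsilyloxy)phenyl]ethanone | O=C(CBr)c1ccc(O[Si](C(C)C)(C(C)C)C(C)C)cc1 | intermediate
3 | (R)-2-bromo-1-[4-(triisopropylsilyloxy)phenyl]ethanol | O[C@@H](CBr)c1ccc(O[Si](C(C)C)(C(C)C)C(C)C)cc1 | intermediate
4 | (R)-2-[4-(triisopropylsilyloxy)phenyl]oxirane | C1O[C@@H]1c1ccc(O[Si](C(C)C)(C(C)C)C(C)C)cc1 | intermediate
5 | coniferaldehyde, (E)-3-(4-hydroxy-3-methoxyphenyl)prop-2-enal | COc1cc(/C=C/C=O)ccc1O | starting material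
6 | (E)-3-[3-methoxy-4-(triisopropylsilyloxy)phenyl]prop-2-enal | COc1cc(/C=C/C=O)ccc1O[Si](C(C)C)(C(C)C)C(C)C | intermediate
7 | racemic 2-[(E)-2-(3-methoxy-4-triisopropylsilyloxyphenyl)ethenyl]oxirane | COc1cc(/C=C/C2CO2)ccc1O[Si](C(C)C)(C(C)C)C(C)C | intermediate
8 | 1,3-dithiane | C1CSCSC1 | starting material
9 | 2-lithio-1,3-dithiane | [Li]C1SCCCS1 | intermediate (not isolated)
10 | 2-(tert-butyldimethylsilyl)-1,3-dithiane | CC(C)(C)[Si](C)(C)C1SCCCS1 | intermediate
11 | 2-lithio-2-(tert-butyldimethylsilyl)-1,3-dithiane | [Li]C1([Si](C)(C)C(C)(C)C)SCCCS1 | intermediate (not isolated)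
12 | lithium (S)-2-[2-(tert-butyldimethylsilyl)-1,3-dithian-2-yl]-1-[4-(triisopropylsilyloxy)phenyl]ethanolate | [Li]O[C@@H](CC1([Si](C)(C)C(C)(C)C)SCCCS1)c1ccc(O[Si](C(C)C)(C(C)C)C(C)C)cc1 | intermediate (not isolated)
13 | (S)-2-lithio-2-{2-(tert-butyldimethylsilyloxy)-2-[4-(triisopropylsilyloxy)phenyl]ethyl}-1,3-dithiane | [Li]C1(C[C@H](O[Si](C)(C)C(C)(C)C)c2ccc(O[Si](C(C)C)(C(C)C)C(C)C)cc2)SCCCS1 | intermediate (not isolated)
14 | (1E,7S)-7-(tert-butyldimethylsilyloxy)-1-[3-methoxy-4-(triisopropylsilyloxy)phenyl]-7-[4-(triisopropylsilyloxy)phenyl]-5,5-(propane-1,3-diyldisulfanediyl)hept-1-en-3-ol, both C3 epimers | COc1cc(/C=C/C(O)CC2(C[C@H](O[Si](C)(C)C(C)(C)C)c3ccc(O[Si](C(C)C)(C(C)C)C(C)C)cc3)SCCCS2)ccc1O[Si](C(C)C)(C(C)C)C(C)C | intermediate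
15 | (1E,7S)-7-(tert-butyldimethylsilyloxy)-1-[3-methoxy-4-(triisopropylsilyloxy)phenyl]-7-[4-(triisopropylsilyloxy)phenyl]-5,5-(propane-1,3-diyldisulfanediyl)hept-1-en-3-one | COc1cc(/C=C/C(=O)CC2(C[C@H](O[Si](C)(C)C(C)(C)C)c3ccc(O[Si](C(C)C)(C(C)C)C(C)C)cc3)SCCCS2)ccc1O[Si](C(C)C)(C(C)C)C(C)C | intermediate
16 | (1E,7S)-7-(tert-butyldimethylsilyloxy)-1-[3-methoxy-4-(triisopropylsilyloxy)phenyl]-7-[4-(triisopropylsilyloxy)phenyl]hept-1-ene-3,5-dione, C3 enol form | COc1cc(/C=C/C(O)=C\C(=O)C[C@H](O[Si](C)(C)C(C)(C)C)c2ccc(O[Si](C(C)C)(C(C)C)C(C)C)cc2)ccc1O[Si](C(C)C)(C(C)C)C(C)C | intermediate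
17 | (1E,7S)-7-hydroxy-1-(4-hydroxy-3-methoxyphenyl)-7-(4-hydroxyphenyl)hept-1-ene-3,5-dione, C3 enol form (CNP0206527.1) | COc1cc(/C=C/C(O)=C\C(=O)C[C@H](O)c2ccc(O)cc2)ccc1O | target

**Summary**

Total step count: 10.
Longest linear sequence: 7 steps (steps 1, 2, 3, 7, 8, 9, 10, from 1 to 17).

Steps most likely to fail:

Step 7. What may go wrong: attack at the benzylic carbon of 4, a silyl shift that starts before 4 is consumed, or attack of carbanion 13 at the allylic positions of 7 (SN2' or internal opening) together with decomposition of the electron-rich styryl oxirane. Fallback, setting out from 4 and 6 and returning at 16: the C4–C5 epoxide opening is given up and C3–C4 is made by an aldol reaction instead.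
- 2-Lithio-2-methyl-1,3-dithiane (from 2-methyl-1,3-dithiane and n-BuLi in THF) would open 4 at CH2 to give (S)-2-(2-methyl-1,3-dithian-2-yl)-1-[4-(triisopropylsilyloxy)phenyl]ethanol F1.
- TBSOTf and 2,6-lutidine would give (S)-2-{2-(tert-butyldimethylsilyloxy)-2-[4-(triisopropylsilyloxy)phenyl]ethyl}-2-methyl-1,3-dithiane F2.
- MeI and CaCO3 in wet MeCN would release (S)-4-(tert-butyldimethylsilyloxy)-4-[4-(triisopropylsilyloxy)phenyl]butan-2-one F3.
- Kinetic deprotonation of the methyl group with LiN(i-Pr)2 in THF at −78 °C and addition of aldehyde 6 would give (1E,7S)-7-(tert-butyldimethylsilyloxy)-3-hydroxy-1-[3-methoxy-4-(triisopropylsilyloxy)phenyl]-7-[4-(triisopropylsilyloxy)phenyl]hept-1-en-5-one F4 as both C3 epimers.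
- MnO2 in CH2Cl2 would oxidise the allylic carbinol of F4 to 16.

Step 9. What may go wrong: slow S-methylation of the hindered thioketal, during which the freed, acidic β-diketone is C-methylated at C4 by MeI or loses the C7 silyloxy group by β-elimination. Fallback, setting out from 14 and returning at 16: unmasking and oxidation change places. MeI and CaCO3 in wet MeCN applied to carbinol 14 would give (1E,7S)-7-(tert-butyldimethylsilyloxy)-3-hydroxy-1-[3-methoxy-4-(triisopropylsilyloxy)phenyl]-7-[4-(triisopropylsilyloxy)phenyl]hept-1-en-5-one F5 (the same structure as F4). This β-hydroxy ketone is not a 1,3-dicarbonyl C–H acid and cannot be alkylated at C4. MnO2 in CH2Cl2 would then oxidise C3 to give 16.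

Step 10. What may go wrong: loss of the C7 oxygen by E1cB or quinone-methide-type elimination to the 1,6-diene-3,5-dione, or retro-aldol cleavage, while the slow benzylic TBS ether is being removed; or incomplete cleavage. Fallback, setting out from 15 and returning at 17: the silyl groups are removed while C5 is still a thioketal, so no carbonyl is β to C7. Bu4NF and AcOH in THF on 15 would give (1E,7S)-7-hydroxy-1-(4-hydroxy-3-methoxyphenyl)-7-(4-hydroxyphenyl)-5,5-(propane-1,3-diyldisulfanediyl)hept-1-en-3-one F6. MeI and CaCO3 in wet MeCN would then release the C5 ketone as the last operation and give 17 directly.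

**Further compounds**

F1 | step 7 | (S)-2-(2-methyl-1,3-dithian-2-yl)-1-[4-(triisopropylsilyloxy)phenyl]ethanol | CC1(C[C@H](O)c2ccc(O[Si](C(C)C)(C(C)C)C(C)C)cc2)SCCCS1
F2 | step 7 | (S)-2-{2-(tert-butyldimethylsilyloxy)-2-[4-(triisopropylsilyloxy)phenyl]ethyl}-2-methyl-1,3-dithiane | CC1(C[C@H](O[Si](C)(C)C(C)(C)C)c2ccc(O[Si](C(C)C)(C(C)C)C(C)C)cc2)SCCCS1
F3 | step 7 | (S)-4-(tert-butyldimethylsilyloxy)-4-[4-(triisopropylsilyloxy)phenyl]butan-2-one | CC(=O)C[C@H](O[Si](C)(C)C(C)(C)C)c1ccc(O[Si](C(C)C)(C(C)C)C(C)C)cc1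
F4 | step 7 | (1E,7S)-7-(tert-butyldimethylsilyloxy)-3-hydroxy-1-[3-methoxy-4-(triisopropylsilyloxy)phenyl]-7-[4-(triisopropylsilyloxy)phenyl]hept-1-en-5-one, both C3 epimers | COc1cc(/C=C/C(O)CC(=O)C[C@H](O[Si](C)(C)C(C)(C)C)c2ccc(O[Si](C(C)C)(C(C)C)C(C)C)cc2)ccc1O[Si](C(C)C)(C(C)C)C(C)C
F5 | step 9 | (1E,7S)-7-(tert-butyldimethylsilyloxy)-3-hydroxy-1-[3-methoxy-4-(triisopropylsilyloxy)phenyl]-7-[4-(triisopropylsilyloxy)phenyl]hept-1-en-5-one, both C3 epimers | COc1cc(/C=C/C(O)CC(=O)C[C@H](O[Si](C)(C)C(C)(C)C)c2ccc(O[Si](C(C)C)(C(C)C)C(C)C)cc2)ccc1O[Si](C(C)C)(C(C)C)C(C)C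
F6 | step 10 | (1E,7S)-7-hydroxy-1-(4-hydroxy-3-methoxyphenyl)-7-(4-hydroxyphenyl)-5,5-(propane-1,3-diyldisulfanediyl)hept-1-en-3-one | COc1cc(/C=C/C(=O)CC2(C[C@H](O)c3ccc(O)cc3)SCCCS2)ccc1O
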